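The six-membered ring (C3a–C4–C5–C6–C7–C7a; indane numbering, C1–C3 in the cyclopentanone) is cut at C3a–C4 and C5–C6, the two σ-bonds of a Diels–Alder reaction. A 1-silyloxy diene, C6=C7–C7a=C3a with C7a=C3a inside a preformed, enantiopure cyclopentene, meets an (E)-nitroalkene C4=C5 that already carries the (R)-methyloxirane; one operation sets C3a, C4, C5 and C6. The step exploits the C6 oxygen as diene donor; the nitro group is a regio- and endo-directing stand-in for the C5 oxygen. The C7=C7a alkene with its CH2O arm later becomes the exocyclic methylene and the trans ring fusion by reductive allylic transposition.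

Key step: step 11

Remark (locants and abbreviations): bicyclic compounds are described with the indane numbering of the target, (1R,3Z,3aS,4R,5S,6R,7aS): C1 (ester O), C2 (C=O), C3 (ethylidene), C3a, C4 (oxiranyl), C5 (pentenoate O), C6 (ester O), C7 (=CH2), C7a. "As in the target" means the same spatial arrangement. TBS = tert-butyldimethylsilyl, TES = triethylsilyl.
Remark (assumptions): the 2-bromoallyl silyl ether used in step 6 is taken as a commercial reagent. The enal formed in step 7 is expected as an E/Z mixture at its exocyclic alkene; both isomers converge in step 8. The C2 carbinol centre is only a relay and is oxidised in step 19.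

Step 1
Reactants: 1 cyclopentane-1,2-dione
Product: 2 2-[(tert-butyldimethylsilyl)oxy]cyclopent-2-en-1-one
Conditions: TBSCl, imidazole, DMF, 0 °C to rt
Reagents that add atoms: tert-butyldimethylsilyl chloride, CC(C)(C)[Si](C)(C)Cl
Why: The dione reacts through its enol tautomer, so O-silylation (enol silyl ether formation) should give the protected diosphenol that carries the future C1 oxygen on an sp2 carbon.

Step 2
Reactants: 2 2-[(tert-butyldimethylsilyl)oxy]cyclopent-2-en-1-one
Product: 3 (1S)-2-[(tert-butyldimethylsilyl)oxy]cyclopent-2-en-1-ol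
Conditions: (R)-2-methyl-CBS-oxazaborolidine (cat.), BH3·SMe2, THF, −30 °C; then MeOH
Reagents that add atoms: none
Why: Corey–Bakshi–Shibata reduction, in which the silyloxy-substituted vinyl arm acts as the large group, should deliver hydride to one carbonyl face and set the (S)-carbinol (future C2) that relays chirality to C1.

Step 3
Reactants: 3 (1S)-2-[(tert-butyldimethylsilyl)oxy]cyclopent-2-en-1-ol
Product: 4 tert-butyldimethyl({(5S)-5-[(triethylsilyl)oxy]cyclopent-1-en-1-yl}oxy)silane
Conditions: TESCl, imidazole, CH2Cl2, 0 °C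
Reagents that add atoms: chlorotriethylsilane, CC[Si](Cl)(CC)CC
Why: Silylation of the secondary alcohol; the triethylsilyl ether is chosen because it can later be removed in the presence of secondary TBS ethers.

Step 4
Reactants: 4 tert-butyldimethyl({(5S)-5-[(triethylsilyl)oxy]cyclopent-1-en-1-yl}oxy)silane
Product: 6 (1S,2R,3S)-2-[(tert-butyldimethylsilyl)oxy]-3-[(triethylsilyl)oxy]cyclopentan-1-ol, via alkylborane 5 (not isolated)
Conditions: BH3·THF, THF, 0 °C to rt; then NaOH, H2O2, H2O, 0 °C
Reagents that add atoms: hydrogen peroxide, OO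
Why: Hydroboration–oxidation of the silyl enol ether puts boron on the unsubstituted carbon and adds H and B syn from the face opposite the allylic OTES group, which sets the future C1 centre (OTBS cis to OTES, new OH trans to OTBS).

Step 5
Reactants: 6 (1S,2R,3S)-2-[(tert-butyldimethylsilyl)oxy]-3-[(triethylsilyl)oxy]cyclopentan-1-ol
Product: 7 (2S,3S)-2-[(tert-butyldimethylsilyl)oxy]-3-[(triethylsilyl)oxy]cyclopentan-1-one
Conditions: Dess–Martin periodinane, NaHCO3, CH2Cl2, 0 °C to rt
Reagents that add atoms: none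
Why: Dess–Martin oxidation of the secondary alcohol under buffered, non-epimerising conditions should give the α-silyloxy ketone whose carbonyl carbon becomes C7a.

Step 6
Reactants: 7 (2S,3S)-2-[(tert-butyldimethylsilyl)oxy]-3-[(triethylsilyl)oxy]cyclopentan-1-one; 8 tert-butyl[(2-bromoprop-2-en-1-yl)oxy]dimethylsilane
Product: 9 (1S,2S,3S)-1-{3-[(tert-butyldimethylsilyl)oxy]prop-1-en-2-yl}-2-[(tert-butyldimethylsilyl)oxy]-3-[(triethylsilyl)oxy]cyclopentan-1-ol
Conditions: 8, t-BuLi (2 equiv), Et2O, −78 °C; then 7, −78 °C; H2O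
Reagents that add atoms: none
Why: Bromine–lithium exchange gives the 2-lithioallyl ether, whose 1,2-addition to the ketone (expected anti to the α-OTBS group) forms the C7a–C7 bond; the carbinol configuration does not matter because it is lost in step 7.

Step 7
Reactants: 9 (1S,2S,3S)-1-{3-[(tert-butyldimethylsilyl)oxy]prop-1-en-2-yl}-2-[(tert-butyldimethylsilyl)oxy]-3-[(triethylsilyl)oxy]cyclopentan-1-ol
Product: 10 3-[(tert-butyldimethylsilyl)oxy]-2-{(2R,3S)-2-[(tert-butyldimethylsilyl)oxy]-3-[(triethylsilyl)oxy]cyclopentylidene}propanal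
Conditions: pyridinium chlorochromate, NaOAc, 4 Å molecular sieves, CH2Cl2, rt
Reagents that add atoms: pyridinium chlorochromate, [O-][Cr](=O)(=O)Cl.c1cc[nH+]cc1
Why: Babler–Dauben oxidative transposition: the tertiary allylic chromate ester undergoes a [3,3] shift to the primary allylic chromate, which is oxidised to the tetrasubstituted enal (C6 at the aldehyde level, C7 bearing the CH2OTBS arm).

Step 8
Reactants: 10 3-[(tert-butyldimethylsilyl)oxy]-2-{(2R,3S)-2-[(tert-butyldimethylsilyl)oxy]-3-[(triethylsilyl)oxy]cyclopentylidene}propanal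
Product: 11 tert-butyl{[(1Z)-3-[(tert-butyldimethylsilyl)oxy]-2-{(4S,5R)-5-[(tert-butyldimethylsilyl)oxy]-4-[(triethylsilyl)oxy]cyclopent-1-en-1-yl}prop-1-en-1-yl]oxy}dimethylsilane
Conditions: TBSOTf, Et3N, CH2Cl2, −78 to 0 °C
Reagents that add atoms: tert-butyldimethylsilyl trifluoromethanesulfonate, CC(C)(C)[Si](C)(C)OS(=O)(=O)C(F)(F)F
Why: Soft enolisation (O-silylation of the s-trans enal and γ-deprotonation at the ring CH2 instead of the hindered CH–OTBS) should give the 1-silyloxy diene with the OTBS group cis to the CH2OTBS arm, i.e. in the outside position of the diene.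

Step 9
Reactants: 12 (R)-(2-methyloxiran-2-yl)methanol
Product: 13 (S)-2-methyloxirane-2-carbaldehyde
Conditions: Dess–Martin periodinane, NaHCO3, CH2Cl2, 0 °C; solution used directly
Reagents that add atoms: none
Why: Dess–Martin oxidation of the primary alcohol; the quaternary stereocenter has no α-hydrogen and cannot epimerise (the descriptor changes only through the priority rules).

Step 10
Reactants: 13 (S)-2-methyloxirane-2-carbaldehyde
Product: 16 (R)-2-methyl-2-[(E)-2-nitroethenyl]oxirane, via nitro alcohol 14 (not isolated), via mesylate 15 (not isolated)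
Conditions: MeNO2, KOt-Bu (cat.), THF, 0 °C; then MsCl, Et3N, CH2Cl2, 0 °C
Reagents that add atoms: nitromethane, C[N+](=O)[O-]
Why: Henry addition followed by mesylation and base-induced E1cB elimination should give the thermodynamically favoured (E)-nitroalkene with the oxirane stereocenter untouched.

Step 11
Reactants: 11 the 1-silyloxy diene from step 8; 16 (R)-2-methyl-2-[(E)-2-nitroethenyl]oxirane
Product: 17 5-nitro cycloadduct (2,3,3a,4,5,6-hexahydro-1H-indene with 1-OTBS; 2-OTES; 4-[(2R)-2-methyloxiran-2-yl]; 5-NO2; 6-OTBS; 7-CH2OTBS; C7=C7a alkene; C1/C3a/C4/C6 as in the target; NO2 in the place of the C5 oxygen; C2–O cis to C1–O)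
Conditions: toluene, BHT (cat.), 90 °C, sealed tube
Reagents that add atoms: none
Why: A thermal, concerted but asynchronous normal-electron-demand [4πs+2πs] cycloaddition between the electron-rich 1-silyloxy diene (C6=C7–C7a=C3a) and the nitroalkene (C4=C5); the closest known reaction type is the Diels–Alder reaction of 1-oxygenated dienes with β-substituted nitroalkenes. The cyclohexene ring (C3a, C4, C5, C6, C7, C7a) is closed intermolecularly, suprafacially on both partners, through the transition state that is endo for the nitro group. C6 follows from the Z enol ether (OTBS outside), C5 from the endo nitro group (cis to C6–O), C4 from the E geometry of the dienophile, which places the bulky oxiranyl carbon exo (trans to C3 on C3a), and C3a from attack on the diene face opposite the cis-1,2-bis(silyloxy) unit at C1/C2. The step needs "ortho" regioselectivity (oxygen-bearing C6 to nitro-bearing C5, the most nucleophilic terminus C3a to the β-carbon C4), which the 1-silyloxy donor secures; endo selectivity, which the nitro group and the steric demand of the quaternary oxirane carbon secure; and facial selectivity, which the C1 OTBS group flanking C7a secures. The nitro group is kept as the precursor of the C5 oxygen and the C7=C7a alkene as the precursor of the exocyclic methylene and of C7a–H.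

Step 12
Reactants: 17 the 5-nitro cycloadduct
Product: 19 5-ketone (as 17 but C5=O), via sodium nitronate 18 (not isolated)
Conditions: NaOMe, MeOH/THF, 0 °C; then TiCl3 (aq), NH4OAc (pH ca. 6), 0 °C to rt
Reagents that add atoms: water, O
Why: Nef reaction in its reductive variant: the nitronate is reduced by trivalent titanium to the N–H imine, which hydrolyses near neutral pH to the C5 ketone; no base is present once the ketone exists, so the enolisable C4–H next to the oxirane is not exposed to β-elimination, and the crude ketone is reduced at once.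

Step 13
Reactants: 19 the 5-ketone
Product: 20 5-alcohol (as 17 but C5–OH, configured as in the target)
Conditions: NaBH4, CeCl3·7H2O, MeOH, −78 °C
Reagents that add atoms: none
Why: Hydride reduction under Luche conditions; axial attack anti to the pseudoaxial C6–OTBS group (Felkin–Anh sense) should give the equatorial C5 alcohol cis to the C6 oxygen.

Step 14
Reactants: 21 ethyl pent-2-ynoate
Product: 23 ethyl (2Z)-3-methylpent-2-enoate, via vinylcuprate 22 (not isolated)
Conditions: Me2CuLi (from MeLi and CuI), THF, −78 °C; then MeOH, −78 °C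
Reagents that add atoms: lithium dimethylcuprate, [Li+].C[Cu-]C
Why: syn-Carbocupration of the ynoate and protonation at low temperature, before the vinylcopper can isomerise, place the new methyl cis to hydrogen, which is the Z geometry.

Step 15
Reactants: 23 ethyl (2Z)-3-methylpent-2-enoate
Product: 25 (2Z)-3-methylpent-2-enoic acid, via lithium carboxylate 24 (not isolated)
Conditions: LiOH, THF/H2O, rt; then aq. HCl
Reagents that add atoms: lithium hydroxide, [Li+].[OH-]
Why: Saponification of the ester; the trisubstituted alkene geometry should be retained under these conditions.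

Step 16
Reactants: 20 the 5-alcohol; 25 (2Z)-3-methylpent-2-enoic acid
Product: 26 C5 (2Z)-3-methylpent-2-enoate of 20
Conditions: DIC, DMAP (cat.), CH2Cl2, 0 °C to rt
Reagents that add atoms: none
Why: Steglich esterification of the only free hydroxyl (C5); low temperature and catalytic DMAP are meant to keep the Z enoate from isomerising.

Step 17
Reactants: 26 the C5 ester
Product: 27 diol (26 without the primary TBS and the TES group: 7-CH2OH and 2-OH free; 1-OTBS and 6-OTBS kept)
Conditions: HF·pyridine, pyridine, THF, 0 °C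
Reagents that add atoms: none
Why: Buffered fluoride desilylation should remove the primary allylic TBS ether and the secondary TES ether much faster than the two hindered secondary TBS ethers, and leave the oxirane intact.

Step 18
Reactants: 27 the diol
Product: 30 7-methylidene alcohol (trans-fused octahydroindene; C7a–H as in the target; 2-OH free), via sulfonyl hydrazine 28 (not isolated), via allylic diazene 29 (not isolated)
Conditions: 2-nitrobenzenesulfonylhydrazide, PPh3, DEAD, THF, −30 °C to rt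
Reagents that add atoms: none
Why: Reductive allylic transposition: Mitsunobu displacement of the primary allylic alcohol (faster than that of the hindered secondary C2–OH), loss of sulfinic acid and retro-ene loss of N2 from the monoalkyl diazene deliver hydrogen to C7a and create the exocyclic methylene; delivery anti to the adjacent C1–OTBS group, along the axial trajectory of the half-chair, should give the trans ring fusion.

Step 19
Reactants: 30 the 7-methylidene alcohol
Product: 31 2-ketone (C2=O; C3 is CH2)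
Conditions: Dess–Martin periodinane, NaHCO3, CH2Cl2, 0 °C to rt
Reagents that add atoms: none
Why: Dess–Martin oxidation of the only free (C2) alcohol removes the relay stereocenter.

Step 20
Reactants: 31 the 2-ketone
Product: 35 (3Z)-3-ethylidene enone (1-OTBS and 6-OTBS still in place), via lithium enolate 32 (not isolated), via lithium aldolate 33 (not isolated), via mesylate 34 (not isolated)
Conditions: LiN(SiMe3)2, THF, −78 °C; MeCHO; MsCl, −78 to 0 °C; DBU, rt
Reagents that add atoms: acetaldehyde, CC=O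
Why: Aldol condensation: kinetic enolisation at the C3 methylene (away from the hindered C1–H and faster than at the enoate), aldol addition, mesylation and E1cB elimination; the Z isomer (methyl syn to the carbonyl) is expected because the E isomer suffers A(1,3) strain between the methyl group and the equatorial C3a–C4 bond of the trans-fused ring, and DBU allows equilibration.

Step 21
Reactants: 35 the (3Z)-3-ethylidene enone
Product: 36 1,6-diol (target without the two 2-methylbutanoyl groups)
Conditions: Bu4NF, AcOH, THF, 0 °C to rt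
Reagents that add atoms: none
Why: Fluoride desilylation of both secondary TBS ethers; the acetic acid buffer is meant to suppress migration of the C5 acyl group to the cis C6 hydroxyl and to spare the oxirane and the enone.

Step 22
Reactants: 36 the 1,6-diol; 37 (R)-2-methylbutanoic acid
Product: 38 (1R,3Z,3aS,4R,5S,6R,7aS)-3-ethylidene-7-methylidene-4-[(2R)-2-methyloxiran-2-yl]-5-{[(2Z)-3-methylpent-2-enoyl]oxy}-2-oxooctahydro-1H-indene-1,6-diyl bis[(2R)-2-methylbutanoate]
Conditions: 37 (3 equiv), DIC (3 equiv), DMAP (0.3 equiv), CH2Cl2, 0 °C to rt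
Reagents that add atoms: (R)-2-methylbutanoic acid (second equivalent of 37), OC(=O)[C@H](C)CC
Why: Double Steglich esterification in which each of the two free hydroxyls (C1 and C6) takes up one acyl group, so two equivalents of the enantiopure acid are consumed; carbodiimide activation avoids a ketene pathway that would racemise the α-stereocenter.

Compound list
1 | cyclopentane-1,2-dione | O=C1CCCC1=O | starting material
2 | 2-[(tert-butyldimethylsilyl)oxy]cyclopent-2-en-1-one | O=C1CCC=C1O[Si](C)(C)C(C)(C)C | intermediate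
3 | (1S)-2-[(tert-butyldimethylsilyl)oxy]cyclopent-2-en-1-ol | O[C@H]1CCC=C1O[Si](C)(C)C(C)(C)C | intermediate
4 | tert-butyldimethyl({(5S)-5-[(triethylsilyl)oxy]cyclopent-1-en-1-yl}oxy)silane | CC[Si](CC)(CC)O[C@H]1CCC=C1O[Si](C)(C)C(C)(C)C | intermediate
5 | alkylborane from hydroboration of 4 (not isolated) | B[C@H]1CC[C@H](O[Si](CC)(CC)CC)[C@@H]1O[Si](C)(C)C(C)(C)C | intermediate
6 | (1S,2R,3S)-2-[(tert-butyldimethylsilyl)oxy]-3-[(triethylsilyl)oxy]cyclopentan-1-ol | O[C@H]1CC[C@H](O[Si](CC)(CC)CC)[C@@H]1O[Si](C)(C)C(C)(C)C | intermediate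
7 | (2S,3S)-2-[(tert-butyldimethylsilyl)oxy]-3-[(triethylsilyl)oxy]cyclopentan-1-one | O=C1CC[C@H](O[Si](CC)(CC)CC)[C@@H]1O[Si](C)(C)C(C)(C)C | intermediate
8 | tert-butyl[(2-bromoprop-2-en-1-yl)oxy]dimethylsilane | C=C(Br)CO[Si](C)(C)C(C)(C)C | starting material
9 | (1S,2S,3S)-1-{3-[(tert-butyldimethylsilyl)oxy]prop-1-en-2-yl}-2-[(tert-butyldimethylsilyl)oxy]-3-[(triethylsilyl)oxy]cyclopentan-1-ol | C=C(CO[Si](C)(C)C(C)(C)C)[C@@]1(O)CC[C@H](O[Si](CC)(CC)CC)[C@@H]1O[Si](C)(C)C(C)(C)C | intermediate
10 | 3-[(tert-butyldimethylsilyl)oxy]-2-{(2R,3S)-2-[(tert-butyldimethylsilyl)oxy]-3-[(triethylsilyl)oxy]cyclopentylidene}propanal (E/Z mixture at the exocyclic alkene) | O=CC(CO[Si](C)(C)C(C)(C)C)=C1CC[C@H](O[Si](CC)(CC)CC)[C@@H]1O[Si](C)(C)C(C)(C)C | intermediate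
11 | tert-butyl{[(1Z)-3-[(tert-butyldimethylsilyl)oxy]-2-{(4S,5R)-5-[(tert-butyldimethylsilyl)oxy]-4-[(triethylsilyl)oxy]cyclopent-1-en-1-yl}prop-1-en-1-yl]oxy}dimethylsilane | CC(C)(C)[Si](C)(C)O/C=C(\CO[Si](C)(C)C(C)(C)C)C1=CC[C@H](O[Si](CC)(CC)CC)[C@@H]1O[Si](C)(C)C(C)(C)C | intermediate
12 | (R)-(2-methyloxiran-2-yl)methanol | OC[C@]1(C)CO1 | starting material
13 | (S)-2-methyloxirane-2-carbaldehyde | O=C[C@]1(C)CO1 | intermediate
14 | 1-[(2S)-2-methyloxiran-2-yl]-2-nitroethan-1-ol (carbinol mixture; not isolated) | OC(C[N+](=O)[O-])[C@]1(C)CO1 | intermediate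
15 | 1-[(2S)-2-methyloxiran-2-yl]-2-nitroethyl methanesulfonate (not isolated) | CS(=O)(=O)OC(C[N+](=O)[O-])[C@]1(C)CO1 | intermediate
16 | (R)-2-methyl-2-[(E)-2-nitroethenyl]oxirane | [O-][N+](=O)/C=C/[C@]1(C)CO1 | intermediate
17 | 5-nitro cycloadduct (hexahydroindene; 1-OTBS, 2-OTES, 4-oxiranyl, 5-NO2, 6-OTBS, 7-CH2OTBS, C7=C7a) | CC(C)(C)[Si](C)(C)OCC1=C2[C@H](C[C@H](O[Si](CC)(CC)CC)[C@@H]2O[Si](C)(C)C(C)(C)C)[C@@H]([C@]3(C)CO3)[C@H]([N+](=O)[O-])[C@@H]1O[Si](C)(C)C(C)(C)C | intermediate
18 | sodium nitronate of 17 (not isolated) | CC(C)(C)[Si](C)(C)OCC1=C2[C@H](C[C@H](O[Si](CC)(CC)CC)[C@@H]2O[Si](C)(C)C(C)(C)C)[C@@H]([C@]3(C)CO3)C(=[N+]([O-])[O-])[C@@H]1O[Si](C)(C)C(C)(C)C.[Na+] | intermediate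
19 | 5-ketone | CC(C)(C)[Si](C)(C)OCC1=C2[C@H](C[C@H](O[Si](CC)(CC)CC)[C@@H]2O[Si](C)(C)C(C)(C)C)[C@@H]([C@]3(C)CO3)C(=O)[C@@H]1O[Si](C)(C)C(C)(C)C | intermediate
20 | 5-alcohol | CC(C)(C)[Si](C)(C)OCC1=C2[C@H](C[C@H](O[Si](CC)(CC)CC)[C@@H]2O[Si](C)(C)C(C)(C)C)[C@@H]([C@]3(C)CO3)[C@H](O)[C@@H]1O[Si](C)(C)C(C)(C)C | intermediate
21 | ethyl pent-2-ynoate | CCC#CC(=O)OCC | starting material
22 | lithium (Z)-vinyl(methyl)cuprate from carbocupration of 21 (not isolated) | CCOC(=O)/C([Cu-]C)=C(/C)CC.[Li+] | intermediate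
23 | ethyl (2Z)-3-methylpent-2-enoate | CCOC(=O)/C=C(/C)CC | intermediate
24 | lithium (2Z)-3-methylpent-2-enoate (not isolated) | [Li+].[O-]C(=O)/C=C(/C)CC | intermediate
25 | (2Z)-3-methylpent-2-enoic acid | OC(=O)/C=C(/C)CC | intermediate
26 | C5 (2Z)-3-methylpent-2-enoate of 20 | CC(C)(C)[Si](C)(C)OCC1=C2[C@H](C[C@H](O[Si](CC)(CC)CC)[C@@H]2O[Si](C)(C)C(C)(C)C)[C@@H]([C@]3(C)CO3)[C@H](OC(=O)/C=C(/C)CC)[C@@H]1O[Si](C)(C)C(C)(C)C | intermediate
27 | diol (7-CH2OH, 2-OH; 1-OTBS, 6-OTBS) | OCC1=C2[C@H](C[C@H](O)[C@@H]2O[Si](C)(C)C(C)(C)C)[C@@H]([C@]3(C)CO3)[C@H](OC(=O)/C=C(/C)CC)[C@@H]1O[Si](C)(C)C(C)(C)C | intermediate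
28 | N-allyl-N-(2-nitrophenylsulfonyl)hydrazine from 27 (not isolated) | NN(S(=O)(=O)c4ccccc4[N+](=O)[O-])CC1=C2[C@H](C[C@H](O)[C@@H]2O[Si](C)(C)C(C)(C)C)[C@@H]([C@]3(C)CO3)[C@H](OC(=O)/C=C(/C)CC)[C@@H]1O[Si](C)(C)C(C)(C)C | intermediate
29 | allylic monoalkyl diazene (not isolated) | N=NCC1=C2[C@H](C[C@H](O)[C@@H]2O[Si](C)(C)C(C)(C)C)[C@@H]([C@]3(C)CO3)[C@H](OC(=O)/C=C(/C)CC)[C@@H]1O[Si](C)(C)C(C)(C)C | intermediate
30 | 7-methylidene alcohol (trans-fused; 2-OH) | C=C1[C@@H]2[C@H](C[C@H](O)[C@@H]2O[Si](C)(C)C(C)(C)C)[C@@H]([C@]3(C)CO3)[C@H](OC(=O)/C=C(/C)CC)[C@@H]1O[Si](C)(C)C(C)(C)C | intermediate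
31 | 2-ketone | C=C1[C@@H]2[C@H](CC(=O)[C@@H]2O[Si](C)(C)C(C)(C)C)[C@@H]([C@]3(C)CO3)[C@H](OC(=O)/C=C(/C)CC)[C@@H]1O[Si](C)(C)C(C)(C)C | intermediate
32 | lithium enolate of 31 (C2–O, C2=C3; not isolated) | C=C1[C@@H]2[C@H](C=C([O-])[C@@H]2O[Si](C)(C)C(C)(C)C)[C@@H]([C@]3(C)CO3)[C@H](OC(=O)/C=C(/C)CC)[C@@H]1O[Si](C)(C)C(C)(C)C.[Li+] | intermediate
33 | lithium aldolate (3-(1-oxidoethyl); diastereomer mixture; not isolated) | C=C1[C@@H]2[C@H](C(C(C)[O-])C(=O)[C@@H]2O[Si](C)(C)C(C)(C)C)[C@@H]([C@]3(C)CO3)[C@H](OC(=O)/C=C(/C)CC)[C@@H]1O[Si](C)(C)C(C)(C)C.[Li+] | intermediate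
34 | aldol mesylate (not isolated) | C=C1[C@@H]2[C@H](C(C(C)OS(C)(=O)=O)C(=O)[C@@H]2O[Si](C)(C)C(C)(C)C)[C@@H]([C@]3(C)CO3)[C@H](OC(=O)/C=C(/C)CC)[C@@H]1O[Si](C)(C)C(C)(C)C | intermediate
35 | (3Z)-3-ethylidene enone, 1,6-bis-TBS ether | C=C1[C@@H]2[C@H](/C(=C/C)C(=O)[C@@H]2O[Si](C)(C)C(C)(C)C)[C@@H]([C@]3(C)CO3)[C@H](OC(=O)/C=C(/C)CC)[C@@H]1O[Si](C)(C)C(C)(C)C | intermediate
36 | 1,6-diol | C=C1[C@@H]2[C@H](/C(=C/C)C(=O)[C@@H]2O)[C@@H]([C@]3(C)CO3)[C@H](OC(=O)/C=C(/C)CC)[C@@H]1O | intermediate
37 | (R)-2-methylbutanoic acid | OC(=O)[C@H](C)CC | starting material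
38 | (1R,3Z,3aS,4R,5S,6R,7aS)-3-ethylidene-7-methylidene-4-[(2R)-2-methyloxiran-2-yl]-5-{[(2Z)-3-methylpent-2-enoyl]oxy}-2-oxooctahydro-1H-indene-1,6-diyl bis[(2R)-2-methylbutanoate] | C=C1[C@@H]2[C@H](/C(=C/C)C(=O)[C@@H]2OC(=O)[C@H](C)CC)[C@@H]([C@]2(C)CO2)[C@H](OC(=O)/C=C(/C)CC)[C@@H]1OC(=O)[C@H](C)CC | target

Total steps: 22. Longest linear sequence: 18 steps (1–8, 11–13, 16–22).

Steps most likely to fail

Step 11. The cycloaddition may be slow at the hindered β-carbon of the nitroalkene. The nitroalkene may instead react as a heterodiene across the C6=C7 enol ether. Endo or facial selectivity may erode. The fallback sets out from aldehyde 13 and diene 11 and changes the activating group from nitro to formyl. Wittig homologation of 13 with (triphenylphosphoranylidene)acetaldehyde would give (E)-3-[(2R)-2-methyloxiran-2-yl]prop-2-enal F1. Its thermal Diels–Alder reaction with 11 (same regiochemistry and endo preference, no heterodiene pathway) would give the 5-formyl cycloadduct F2. Copper-catalysed aerobic deformylation (Cu(OAc)2, 2,2′-bipyridine, DABCO, O2, DMF) would then give ketone 19, where the route is rejoined.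

Step 12. The nitronate may lose the C6 silyloxy group by β-elimination. Once the ketone is formed, enolisation at C4 may open the oxirane. The TES ether may be lost in the aqueous buffer. The fallback sets out from 17 and avoids carbanion chemistry. Reduction with aluminium amalgam (Al–Hg, THF/H2O) would give the 5-amine F3. Dehydrogenation with IBX in DMSO would give the N–H 5-imine F4. Its hydrolysis on neutral aqueous work-up returns to ketone 19.

Step 20. The E1cB elimination may give the E isomer or an E/Z mixture that does not equilibrate, and C1 may epimerise under DBU. The fallback sets out from ketone 31 and fixes the geometry before the methyl group is introduced. Claisen formylation (NaH, HCO2Et) would give the 3-(hydroxymethylidene) ketone F5. Chelation-controlled triflation of its lithium enolate (LiN(SiMe3)2, PhNTf2) would give the (Z)-enol triflate F6 with the OTf group syn to the carbonyl. Substitution with Me2CuLi (or MeMgBr with Fe(acac)3), which proceeds with retention, returns to enone 35.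

Further compounds
F1 | step 11 | (E)-3-[(2R)-2-methyloxiran-2-yl]prop-2-enal | O=C/C=C/[C@]1(C)CO1
F2 | step 11 | 5-formyl cycloadduct (as 17 with CHO in place of NO2) | CC(C)(C)[Si](C)(C)OCC1=C2[C@H](C[C@H](O[Si](CC)(CC)CC)[C@@H]2O[Si](C)(C)C(C)(C)C)[C@@H]([C@]3(C)CO3)[C@H](C=O)[C@@H]1O[Si](C)(C)C(C)(C)C
F3 | step 12 | 5-amine (as 17 with NH2 in place of NO2) | CC(C)(C)[Si](C)(C)OCC1=C2[C@H](C[C@H](O[Si](CC)(CC)CC)[C@@H]2O[Si](C)(C)C(C)(C)C)[C@@H]([C@]3(C)CO3)[C@H](N)[C@@H]1O[Si](C)(C)C(C)(C)C
F4 | step 12 | N–H 5-imine | CC(C)(C)[Si](C)(C)OCC1=C2[C@H](C[C@H](O[Si](CC)(CC)CC)[C@@H]2O[Si](C)(C)C(C)(C)C)[C@@H]([C@]3(C)CO3)C(=N)[C@@H]1O[Si](C)(C)C(C)(C)C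
F5 | step 20 | 3-(hydroxymethylidene) ketone (chelated enol, OH syn to C=O) | C=C1[C@@H]2[C@H](/C(=C/O)C(=O)[C@@H]2O[Si](C)(C)C(C)(C)C)[C@@H]([C@]3(C)CO3)[C@H](OC(=O)/C=C(/C)CC)[C@@H]1O[Si](C)(C)C(C)(C)C
F6 | step 20 | (Z)-enol triflate (OTf syn to C=O) | C=C1[C@@H]2[C@H](/C(=C/OS(=O)(=O)C(F)(F)F)C(=O)[C@@H]2O[Si](C)(C)C(C)(C)C)[C@@H]([C@]3(C)CO3)[C@H](OC(=O)/C=C(/C)CC)[C@@H]1O[Si](C)(C)C(C)(C)C
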